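(The data are calculated from invented constants; noise was put on by code.)

Answer 4 questions about ash, a closed, stirred flask in which free enzyme turns starting material into target while a trace of impurity is present.

common to all: free enzyme 40 µM; impurity 49 µM; temperature 5 °C

| flask | starting material | remark | time |
|---|---|---|---|
| ash | 0.20 M | the very flask that is asked about, followed so far |  |
| larch | 0.30 M | run made earlier |  |
| flask | 0.20 M |  | 5.0 h |

| ash: time / h | ash: target / % | larch: time / min | larch: target / % |
|---|---|---|---|
| 0.333 | 27.4 | 10.0 | 10.7 |
| 1.00 | 30.1 | 20.0 | 11.3 |
| 2.00 | 30.2 | 30.0 | 12.4 |
| 3.00 | 28.6 | 60.0 | 12.6 |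
| 4.00 | 28.9 | 120 | 11.8 |

(each reading ± 0.5 percentage points)

- south: at 5.0 h take out 90% of the target then present, then wait 2.5 h
- west: change nothing and wait 2.5 h more
- north-east: at 5.0 h add free enzyme, 50.0% of the amount charged, then wait 2.5 h
- south-east: at 5.0 h raise the temperature by 20 K, then wait 2.5 h

- target that was removed still counts
- what may be going on: free enzyme -> unfolded enzyme; starting material + free enzyme -> target + free enzyme; free enzyme + target -> spent catalyst A; free enzyme + impurity -> spent catalyst B
- additions bring no volume worth counting
- the earlier runs do not show what temperature does; that part of a forecast is a guess

- target, in percent of the starting material first charged, at 5.0 h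
- the option that brings most further target ("none" if no option brings more than 2 percentage points) (south / west / north-east / south-east / none)
- target present, with what was taken out counted in, in percent of the starting material first charged, after south
- target present, with what was taken out counted in, in percent of the starting material first charged, after north-east

Start from the plateau. The ash readings from 1.00 h to 4.00 h scatter round a mean of 29.4%, so take that as target at 5.0 h and read free enzyme as no longer working. South, west and south-east then have nothing to work with, so expect each to gain less than 2 percentage points.

Next count the impurity surplus, c(impurity) minus c(free enzyme) as charged, 9.00 µM. Less free enzyme is charged than impurity, so this surplus should stay behind in ash. North-east adds 20.0 µM, and the surplus takes its share, leaving 11.0 µM of free enzyme.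

Now replace the falling enzyme curve by its mean, the full charge working for one life. The first ash reading lies 2.1 points below the plateau, which reads as a life of 7.50 min, so each enzyme makes about 196 min⁻¹. At that rate the enzyme left by the count needs 65.3 min for the remaining starting material, less than the 2.5 h allowed. Commit north-east to about 100 percent.

The weak link is that constant rate. Test it on larch, whose plateau of 12.3% is 36.8 mM of target, less than the 58.9 mM in ash on the same enzyme and impurity. Read this as more starting material slowing the enzyme, so a draining flask should run no slower.

The forecast gives 29.4% for now, north-east as best, 29.5% after south and 35.5% after north-east: “Leftover impurity and the target present will kill part of it, so I expect about +6.” The reckoning above differs from it on north-east.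

The flask gives 29.5% at 5.0 h. Best is north-east, gaining 70 points, while south, west and south-east each gain 0 points. South ends at 29.5% and north-east at 99.1%, which is 64 points above the forecast.

    free enzyme → unfolded enzyme (k = 7.30 × 10⁻⁶ s⁻¹, Ea = 278 kJ mol⁻¹)
    starting material + free enzyme → target + free enzyme, rate k2*[starting material]*[free enzyme]/(1 + ([starting material]/Km2) + ([starting material]/Ksi2)^2) (0.500 M, 31.0 mM, k = 1300 M⁻¹ s⁻¹, Ea = 37.0 kJ mol⁻¹)
    free enzyme + target → spent catalyst A (k = 0.00730 M⁻¹ s⁻¹, Ea = 46.0 kJ mol⁻¹)
    free enzyme + impurity → spent catalyst B (k = 180 M⁻¹ s⁻¹, Ea = 45.0 kJ mol⁻¹)
    (constants at 5 °C)

Ash stalls through free enzyme + impurity: the run without that step reaches >99.9% at 5.0 h, against 29.5%. Ash holds 22% of its impurity charge at 5.00 h, or 10.8 µM, close to the surplus of 9.00 µM and less than the 20.0 µM added. Now take the neighbour charged with 20.0 µM of impurity. Its surplus is −20.0 µM, so the count leaves free enzyme over once the impurity has taken its share, and the neighbour should carry its charge on to target. The neighbour gives >99.9% at 5.0 h, with its free enzyme at 0% by then and 50.1% of the catalyst charged standing as spent catalyst A.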